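**Assumption:** the target (5,7-dihydroxy-2-pentadecyl-4H-chromen-4-one) has no stereocentre and no stereogenic double bond, so it is achiral and "single enantiomer" calls for no stereocontrol. The route has not been run; step 4 rests on analogy to the known carbonylative annulation of o-iodophenol acetates.

## Retrosynthetic overview

1. The pyranone ring is cut at three bonds at once (C4–C4a, C3–C4, O1–C2): a Pd-catalysed carbonylative annulation of an o-iodophenol equivalent, CO and heptadec-1-yne. The usual phloroacetophenone/Baker–Venkataraman route is not used.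
2. The aryl partner is C3-symmetric 2-iodophloroglucinol triacetate from phloroglucinol; symmetry removes every regiochemical question, and the acetates fall off in the annulation pot.
3. Heptadec-1-yne comes from 1-bromopentadecane and acetylide.
4. Ring order: the benzene ring is bought; the pyranone ring is formed last, in one pot, by 6-endo closure through an enaminone.

## Route

**Step 1**
Reactants: 1 phloroglucinol (benzene-1,3,5-triol)
Product: 2 2-iodobenzene-1,3,5-triol
Conditions: I2 (1.0 equiv), NaHCO3 (1.1 equiv), THF/H2O 1:1, 0 °C, 20 min; extract, use crude at once (light-sensitive)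
Reagents that add atoms: iodine, II
Why: Electrophilic aromatic iodination of the phenoxide; the three ring CH positions are equivalent by symmetry, so only mono- versus poly-iodination matters, and that is held by one equivalent of I2 at 0 °C.

**Step 2**
Reactants: 2 2-iodobenzene-1,3,5-triol
Product: 3 2-iodobenzene-1,3,5-triyl triacetate
Conditions: Ac2O (4 equiv), pyridine (5 equiv), DMAP (5 mol%), CH2Cl2, 0 °C → rt; recrystallise
Reagents that add atoms: acetic anhydride, CC(=O)OC(C)=O
Why: DMAP-catalysed O-acylation turns the fragile, electron-rich iodotriol into a stable, less electron-rich aryl iodide that undergoes oxidative addition more readily; the C–I bond is inert to these conditions.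

**Step 3**
Reactants: 4 1-bromopentadecane
Product: 5 heptadec-1-yne
Conditions: LiC≡CH·H2NCH2CH2NH2 (1.5 equiv), DMSO, 10 °C → rt, 3 h
Reagents that add atoms: lithium acetylide–ethylenediamine complex, [Li+].[C-]#C.NCCN
Why: SN2 alkylation of an acetylide by an unhindered primary bromide in a dipolar aprotic solvent gives the terminal alkyne without dialkylation or isomerisation.

**Step 4**
Reactants: 3 2-iodobenzene-1,3,5-triyl triacetate, 5 heptadec-1-yne
Product: 9 5,7-dihydroxy-2-pentadecyl-4H-chromen-4-one, via ynone triacetate 6 (not isolated), via enaminone phenol 7 (not isolated), via chromone diacetate 8 (not isolated)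
Conditions: PdCl2(PPh3)2 (5 mol%), dppp (5 mol%), thiourea (5 mol%), CO (balloon, 1 atm), Et2NH/DMF 1:4, DBU (2 equiv), 40 °C, 24–48 h; then MeOH, rt, 2 h; 1 M HCl work-up
Reagents that add atoms: carbon monoxide, [C-]#[O+] (stays in 9); diethylamine, CCNCC (only in intermediate 7, expelled again)
Why: Pd-catalysed carbonylative Sonogashira coupling/annulation: oxidative addition, CO insertion and alkynylation give ynone 6; Et2NH then adds to the ynone and cleaves an ortho acetate to give 7, whose phenol closes exclusively 6-endo by addition–elimination to chromone 8 (no aurone), and DBU/MeOH transesterification frees the last two phenols.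

## Compound list

1 | phloroglucinol (benzene-1,3,5-triol) | Oc1cc(O)cc(O)c1 | starting material
2 | 2-iodobenzene-1,3,5-triol | Oc1cc(O)c(I)c(O)c1 | intermediate
3 | 2-iodobenzene-1,3,5-triyl triacetate | CC(=O)Oc1cc(OC(C)=O)c(I)c(OC(C)=O)c1 | intermediate
4 | 1-bromopentadecane | CCCCCCCCCCCCCCCBr | starting material
5 | heptadec-1-yne | CCCCCCCCCCCCCCCC#C | intermediate
6 | 2-(octadec-2-ynoyl)benzene-1,3,5-triyl triacetate (ynone triacetate) | CCCCCCCCCCCCCCCC#CC(=O)c1c(OC(C)=O)cc(OC(C)=O)cc1OC(C)=O | intermediate (not isolated)
7 | 4-[(2E)-3-(diethylamino)octadec-2-enoyl]-5-hydroxy-1,3-phenylene diacetate (enaminone phenol) | CCN(CC)/C(CCCCCCCCCCCCCCC)=C/C(=O)c1c(O)cc(OC(C)=O)cc1OC(C)=O | intermediate (not isolated)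
8 | 4-oxo-2-pentadecyl-4H-chromene-5,7-diyl diacetate (chromone diacetate) | CCCCCCCCCCCCCCCc1cc(=O)c2c(OC(C)=O)cc(OC(C)=O)cc2o1 | intermediate (not isolated)
9 | 5,7-dihydroxy-2-pentadecyl-4H-chromen-4-one (achiral) | CCCCCCCCCCCCCCCc1cc(=O)c2c(O)cc(O)cc2o1 | target

## Summary

Total step count: 4.
Longest linear sequence: 3 steps (1 → 2 → 3 → 9); the side branch 4 → 5 joins in step 4.

**Steps most likely to fail, with fallbacks**

**Step 4 (carbonylative annulation).** Risks are diethylamide formation from the aroyl-palladium species, protodeiodination, and loss of the acetates before coupling. The fallback sets out from 5 and comes back at 9. It brings in the carbonyl carbon already attached to the arene instead of from CO. Acyl Sonogashira coupling of 5 with purchased 2,4,6-trimethoxybenzoyl chloride (COc1cc(OC)c(C(=O)Cl)c(OC)c1), using PdCl2(PPh3)2, CuI and Et3N in THF at rt, gives 1-(2,4,6-trimethoxyphenyl)octadec-2-yn-1-one F1. Heating this in 48% aqueous HBr/AcOH at reflux adds HBr and water across the ynone, cleaves the three methyl ethers and closes the ring by 6-endo addition–elimination/cyclodehydration, giving 9 directly.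

**Step 1 (mono-iodination of phloroglucinol).** Risks are over-iodination and decomposition of the free iodotriol. The fallback sets out from 1 and comes back at 3, bypassing 2. Phloroglucinol is acetylated first (Ac2O, pyridine, rt) to benzene-1,3,5-triyl triacetate F2. This much less activated but still symmetric arene is then iodinated with NIS (1.05 equiv) and TfOH in MeCN at 0 °C → rt. The first iodine deactivates and shields the ring, so the reaction stops at the mono-iodide, which is 3.

**Step 3 (acetylide alkylation).** Risks are E2 elimination and poor solubility of the C15 bromide in DMSO. The fallback sets out from 4 and comes back at 5, with the polarity reversed. Compound 4 is converted with Mg in THF into pentadecylmagnesium bromide F3. This is coupled under copper catalysis (CuCl2 3 mol%, THF/NMP, 0 °C) with purchased (bromoethynyl)triisopropylsilane (BrC#C[Si](C(C)C)(C(C)C)C(C)C) to give (heptadec-1-yn-1-yl)tri(propan-2-yl)silane F4. TBAF in THF removes the silyl group and delivers 5.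

## Further compounds

F1 | step 4 | 1-(2,4,6-trimethoxyphenyl)octadec-2-yn-1-one | CCCCCCCCCCCCCCCC#CC(=O)c1c(OC)cc(OC)cc1OC
F2 | step 1 | benzene-1,3,5-triyl triacetate | CC(=O)Oc1cc(OC(C)=O)cc(OC(C)=O)c1
F3 | step 3 | pentadecylmagnesium bromide | CCCCCCCCCCCCCCC[Mg]Br
F4 | step 3 | (heptadec-1-yn-1-yl)tri(propan-2-yl)silane | CCCCCCCCCCCCCCCC#C[Si](C(C)C)(C(C)C)C(C)C
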